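- At 35 °C the step from substrate to target has the constant 4.00, worked from its listed value and enthalpy. So once the two have equilibrated (a pre-equilibrium), 80.0% of the pool c(substrate) + c(target) stands as target. We call this fraction the target share, and we reckon target as share times the fraction of the charge left in the pool.

all flasks: substrate 1.5 M; time 8.0 min
- south-west: temperature 35 °C
- south: temperature 65 °C
- south-east: temperature 50 °C
- west: temperature 80 °C

* the best flask by amount of target, in percent of the substrate charged; "all alike" if 1.5 percentage points covers them all (south-west / south / south-east / west / all alike)
* amount of target at the end, in percent of the substrate charged, south-west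
* amount of target at the end, in percent of the substrate charged, south
* amount of target at the end, in percent of the substrate charged, south-east
* amount of target at the end, in percent of the substrate charged, west

- in percentages every species weighs as the substrate in it: one side product counts as two
- for target the crystals are counted in
- as a solid, counted per litre of solution: crystals
- at 50 °C the constants are as listed, elsewhere as the activation energies and enthalpies make them
- in a conversion other conformer counts as not yet reacted; third conformer counts as reacted

    substrate ⇌ other conformer (K1 = 0.514, k1 = 0.00343 s⁻¹, Ea1 = 90.0 kJ mol⁻¹, ΔH1 = 4.00 kJ mol⁻¹)
    substrate ⇌ target (K2 = 1.4, k2 = 0.0302 s⁻¹, Ea2 = 80.0 kJ mol⁻¹, ΔH2 = −58.0 kJ mol⁻¹)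
    other conformer → isomer of the product (k3 = 0.0576 s⁻¹, Ea3 = 94.0 kJ mol⁻¹)
    other conformer ⇌ third conformer (K4 = 1.9, k4 = 0.00512 s⁻¹, Ea4 = 82.0 kJ mol⁻¹, ΔH4 = −32.0 kJ mol⁻¹)
    third conformer → third product (k5 = 0.0303 s⁻¹, Ea5 = 81.0 kJ mol⁻¹)
    substrate + target → side product (k6 = 0.00211 M⁻¹ s⁻¹, Ea6 = 53.0 kJ mol⁻¹)
    crystals ⇌ target, rate k7*(cs7 - [target]) while solid is left; crystals form when [target] > cs7 (cs7 = 1.1 M, k7 = 0.0168 s⁻¹)
    (constants at 50 °C)

- From above, in the south-west flask, a pool that loses nothing gives the share, 80.0% of the charge, as target in solution. That is 1.20 M, above the solubility 1.1 M, so in such a pool crystals form. With dissolved target held at the solubility and substrate at that value over the constant, target with its crystals counted is 81.7%, and this is our first bound.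
- The pool drains two ways. Substrate leaks into the other conformer at 6.72 × 10⁻⁴ s⁻¹, and each side product removes two units of pool, with 8.08 × 10⁻⁴ M⁻¹ s⁻¹. The fraction left therefore obeys a first-order plus a second-order loss, which integrates exactly.
- From below, we take the worst case. The whole pool leaks as if it were substrate, and the product c(substrate)·c(target) is a quarter of the pool squared, its largest possible value. The fraction left is then 58.0%, so target is 46.4%.
- The mix relaxes with a time of 1.88 min, shorter than 8.0 min, so the share applies at the end.
- To tighten the top, we hold the pool at the equilibrium mix from the start. The fraction left becomes 79.4%, and target 63.6%. The flask really starts from pure substrate, so we take this as the top of the bracket by judgement, not by proof. It means 0.954 M of dissolved target, below the solubility 1.1 M, so we expect no crystals.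
- The hotter flasks have smaller shares: 35.0% in the south flask and 18.3% in the west flask. In the south-east flask the share is 58.3%, and the same equilibrium-mix reckoning gives about 19.1%. So we commit to south-west as the best flask, its floor standing above these three figures, with target a little under the top of its bracket.
- The forecast names south-west, with 59.5% for south-west, 0.4% for south, 22% for south-east and 0% for west. Its grounds begin from the picture “Substrate leaks through the other conformer to the isomer”. Its south-west figure lies inside our bracket.
- The simulation gives south-west as best, with 60.2% for south-west, 0.368% for south, 20.9% for south-east and 0% for west. The south-west value also lies inside the bracket.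
- The way back from target to substrate is the main reason for the empty west flask: with it struck out, target there reads 84.4% instead of 0%. The target share expresses that way back, and the south-west reading of target over pool at 8.00 min is 80.9%, against a share of 80.0%. In the south-east flask, a share of 58.3% of the pool left, which is 34.9% of the charge, gives 20.4%, and that flask reads 20.9%.

The numbers of this flask were set for the occasion.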